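**Strategy.** The route rests on cutting the glutarate chain between the ester carbonyl carbon (C5) and its α-CH2 (C4). The 1,3-relationship of that carbonyl to the tertiary carbinol C3–OH is read as the retron of a carbonylative epoxide opening. In one pot, cobaltate opens the CH2 of the enantiopure 2,2-disubstituted epoxide 10, CO inserts to make the C4–C5 bond, and the transient oxetan-2-one 12 is passed onto propargylic alcohol 4. Both halves are thereby joined while C3 and its C–O bond stay untouched. The epoxide comes from (R)-citramalic acid; the Z-alkene is carried as an alkyne and released last by cis-semi-hydrogenation.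

Key step: step 7

Remark: the target stereocentre is (3R) (ester arm outranks acid arm). The descriptor reads S in 12 and 13 only because CIP priorities change; the spatial arrangement taken from (R)-citramalic acid is never altered.

**Step 1**
Reactants: 1 4-bromo-2,6-dimethoxyphenol
Product: 2 (4-bromo-2,6-dimethoxyphenoxy)tri(propan-2-yl)silane
Conditions: TIPSCl, imidazole, DMF, 40 °C
Reagents that add atoms: triisopropylsilyl chloride, CC(C)[Si](Cl)(C(C)C)C(C)C
Why: Imidazole-promoted silyl ether formation masks the acidic phenol, which would otherwise quench the alkoxide catalyst of step 7; the hindered aryl TIPS ether should resist that alkoxide.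

**Step 2**
Reactants: 2 (4-bromo-2,6-dimethoxyphenoxy)tri(propan-2-yl)silane; 3 prop-2-yn-1-ol
Product: 4 3-[3,5-dimethoxy-4-(triisopropylsilyloxy)phenyl]prop-2-yn-1-ol
Conditions: Pd(PhCN)2Cl2 (3 mol%), [tBu3PH]BF4 (6 mol%), CuI (2 mol%), iPr2NH, 1,4-dioxane, rt to 40 °C
Reagents that add atoms: none
Why: Sonogashira coupling; the bulky electron-rich phosphine should allow oxidative addition into the electron-rich aryl bromide under mild conditions, and the free propargylic OH is tolerated.

**Step 3**
Reactants: 5 (R)-citramalic acid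
Product: 6 2-[(4R)-2,2,4-trimethyl-5-oxo-1,3-dioxolan-4-yl]acetic acid
Conditions: 2,2-dimethoxypropane, TsOH·H2O (cat.), acetone, rt
Reagents that add atoms: 2,2-dimethoxypropane, COC(C)(C)OC
Why: Acid-catalysed transacetalisation closes the α-hydroxy acid unit to the five-membered 1,3-dioxolan-4-one, which differentiates the two carboxyl groups without touching the stereocentre.

**Step 4**
Reactants: 6 2-[(4R)-2,2,4-trimethyl-5-oxo-1,3-dioxolan-4-yl]acetic acid
Product: 7 tert-butyl 2-[(4R)-2,2,4-trimethyl-5-oxo-1,3-dioxolan-4-yl]acetate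
Conditions: tBuOC(=NH)CCl3, BF3·OEt2 (cat.), CH2Cl2–cyclohexane, 0 °C to rt
Reagents that add atoms: tert-butyl 2,2,2-trichloroacetimidate, CC(C)(C)OC(=N)C(Cl)(Cl)Cl
Why: Trichloroacetimidate tert-butylation (acid-catalysed O-alkylation of the free carboxylic acid) installs an ester that is inert to hydride and alkoxide and too hindered to lactonise later.

**Step 5**
Reactants: 7 tert-butyl 2-[(4R)-2,2,4-trimethyl-5-oxo-1,3-dioxolan-4-yl]acetate
Product: 8 tert-butyl (3R)-3,4-dihydroxy-3-methylbutanoate
Conditions: NaBH4, EtOH, 0 °C to rt; aq. NH4Cl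
Reagents that add atoms: none
Why: Borohydride reduction of the activated acylal-type lactone (hydride addition, loss of acetone, reduction of the α-hydroxy aldehyde) should give the 1,2-diol while the tert-butyl ester is left alone.

**Step 6**
Reactants: 8 tert-butyl (3R)-3,4-dihydroxy-3-methylbutanoate
Product: 10 tert-butyl 2-[(2R)-2-methyloxiran-2-yl]acetate, via primary tosylate 9 (not isolated)
Conditions: TsCl, Et3N, Bu2SnO (2 mol%), CH2Cl2, 0 °C to rt; then K2CO3, MeOH, rt
Reagents that add atoms: none
Why: Tin-catalysed selective sulfonylation of the primary hydroxyl (Martinelli conditions) is followed by 3-exo-tet Williamson closure by the tertiary alkoxide; no bond to the stereocentre is broken, so its configuration is retained.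

**Step 7**
Reactants: 10 tert-butyl 2-[(2R)-2-methyloxiran-2-yl]acetate; 11 carbon monoxide; 4 3-[3,5-dimethoxy-4-(triisopropylsilyloxy)phenyl]prop-2-yn-1-ol
Product: 13 1-tert-butyl 5-{3-[3,5-dimethoxy-4-(triisopropylsilyloxy)phenyl]prop-2-yn-1-yl} (3S)-3-hydroxy-3-methylpentanedioate, via β-lactone 12 (not isolated)
Conditions: [(ClTPP)Al(THF)2][Co(CO)4] (3 mol%; ClTPP = tetrakis(4-chlorophenyl)porphyrinato), CO (60 bar), Et2O, 25–40 °C; vent; then 4, NaHMDS (0.15 equiv), THF, 0 °C
Reagents that add atoms: none
Why: One-pot epoxide alkoxycarbonylation: the Al(III) cation activates the epoxide, Co(CO)4− attacks the unsubstituted CH2 in an SN2 step, CO migratory insertion creates the acyl–CH2 bond, and the aluminium alkoxide closes onto the acyl cobalt (4-exo-trig) to give oxetan-2-one 12, whose acyl–oxygen bond is then cleaved by the sodium alkoxide of 4. The closest known reaction type is the regioselective ring-expanding carbonylation of 2,2-disubstituted epoxides to β,β-disubstituted β-lactones, followed by their alcoholysis to tertiary aldol-type esters. No stereocentre is created; C3 keeps its configuration because no bond to it is broken in either stage. The step needs attack at CH2 rather than at the quaternary carbon, which the steric bias and a weakly donating ether solvent (keeping the opening SN2-like) should secure. It also needs acyl–O rather than alkyl–O cleavage of 12, which is secured because the tertiary C–O cannot undergo SN2 and the strained lactone is far more electrophilic than the tert-butyl ester. The tertiary alkoxide formed is reprotonated by further 4, so only catalytic base is needed, and the alkyne never meets cobalt carbonyl under CO pressure.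

**Step 8**
Reactants: 13 1-tert-butyl 5-{3-[3,5-dimethoxy-4-(triisopropylsilyloxy)phenyl]prop-2-yn-1-yl} (3S)-3-hydroxy-3-methylpentanedioate
Product: 15 (3R)-3-hydroxy-5-{[3-(4-hydroxy-3,5-dimethoxyphenyl)prop-2-yn-1-yl]oxy}-3-methyl-5-oxopentanoic acid, via silyl-protected acid 14 (not isolated)
Conditions: TFA–CH2Cl2 (1:4), anisole, 0 °C; evaporate; then TBAF/AcOH (1:1), THF, 0 °C to rt; pH 3–4 work-up
Reagents that add atoms: none
Why: Acidolysis of the tert-butyl ester (E1 loss of isobutene; the propargylic ester cannot ionise) is followed by buffered fluoride cleavage of the aryl Si–O bond, with acetic acid keeping the carboxyl protonated so that no cyclic-anhydride scrambling of C3 is expected.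

**Step 9**
Reactants: 15 (3R)-3-hydroxy-5-{[3-(4-hydroxy-3,5-dimethoxyphenyl)prop-2-yn-1-yl]oxy}-3-methyl-5-oxopentanoic acid
Product: 16 (3R)-3-hydroxy-5-{[(2Z)-3-(4-hydroxy-3,5-dimethoxyphenyl)prop-2-en-1-yl]oxy}-3-methyl-5-oxopentanoic acid
Conditions: H2 (1 atm), Pd/BaSO4 (5%), quinoline, EtOAc–MeOH, rt, stopped at 1 equiv H2
Reagents that add atoms: none
Why: Lindlar-type cis-semi-hydrogenation on a quinoline-poisoned palladium surface delivers both hydrogens to one face of the alkyne and should give the Z-alkene; the BaSO4 support is chosen because the substrate is a free acid.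

**Compound list**

1 | 4-bromo-2,6-dimethoxyphenol | COc1cc(Br)cc(OC)c1O | starting material
2 | (4-bromo-2,6-dimethoxyphenoxy)tri(propan-2-yl)silane | COc1cc(Br)cc(OC)c1O[Si](C(C)C)(C(C)C)C(C)C | intermediate
3 | prop-2-yn-1-ol | C#CCO | starting material
4 | 3-[3,5-dimethoxy-4-(triisopropylsilyloxy)phenyl]prop-2-yn-1-ol | COc1cc(C#CCO)cc(OC)c1O[Si](C(C)C)(C(C)C)C(C)C | intermediate
5 | (R)-citramalic acid, (2R)-2-hydroxy-2-methylbutanedioic acid | C[C@@](O)(CC(=O)O)C(=O)O | starting material
6 | 2-[(4R)-2,2,4-trimethyl-5-oxo-1,3-dioxolan-4-yl]acetic acid | CC1(C)OC(=O)[C@@](C)(CC(=O)O)O1 | intermediate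
7 | tert-butyl 2-[(4R)-2,2,4-trimethyl-5-oxo-1,3-dioxolan-4-yl]acetate | CC1(C)OC(=O)[C@@](C)(CC(=O)OC(C)(C)C)O1 | intermediate
8 | tert-butyl (3R)-3,4-dihydroxy-3-methylbutanoate | OC[C@](C)(O)CC(=O)OC(C)(C)C | intermediate
9 | tert-butyl (3R)-3-hydroxy-3-methyl-4-(tosyloxy)butanoate | Cc1ccc(cc1)S(=O)(=O)OC[C@](C)(O)CC(=O)OC(C)(C)C | intermediate (not isolated)
10 | tert-butyl 2-[(2R)-2-methyloxiran-2-yl]acetate | C[C@@]1(CC(=O)OC(C)(C)C)CO1 | intermediate
11 | carbon monoxide | [C-]#[O+] | starting material
12 | tert-butyl 2-[(2S)-2-methyl-4-oxooxetan-2-yl]acetate | C[C@@]1(CC(=O)OC(C)(C)C)CC(=O)O1 | intermediate (not isolated)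
13 | 1-tert-butyl 5-{3-[3,5-dimethoxy-4-(triisopropylsilyloxy)phenyl]prop-2-yn-1-yl} (3S)-3-hydroxy-3-methylpentanedioate | CC(C)(C)OC(=O)C[C@@](C)(O)CC(=O)OCC#Cc1cc(OC)c(O[Si](C(C)C)(C(C)C)C(C)C)c(OC)c1 | intermediate
14 | (3R)-5-({3-[3,5-dimethoxy-4-(triisopropylsilyloxy)phenyl]prop-2-yn-1-yl}oxy)-3-hydroxy-3-methyl-5-oxopentanoic acid | COc1cc(C#CCOC(=O)C[C@](C)(O)CC(=O)O)cc(OC)c1O[Si](C(C)C)(C(C)C)C(C)C | intermediate (not isolated)
15 | (3R)-3-hydroxy-5-{[3-(4-hydroxy-3,5-dimethoxyphenyl)prop-2-yn-1-yl]oxy}-3-methyl-5-oxopentanoic acid | COc1cc(C#CCOC(=O)C[C@](C)(O)CC(=O)O)cc(OC)c1O | intermediate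
16 | (3R)-3-hydroxy-5-{[(2Z)-3-(4-hydroxy-3,5-dimethoxyphenyl)prop-2-en-1-yl]oxy}-3-methyl-5-oxopentanoic acid | COc1cc(/C=C\COC(=O)C[C@](C)(O)CC(=O)O)cc(OC)c1O | target

**Step count.** Total: 9 steps. Longest linear sequence: 7 steps (5 → 6 → 7 → 8 → 10 → 13 → 15 → 16, steps 3–9).

**Steps most likely to fail**

1. Step 7. Ring opening of the hindered epoxide by cobaltate may be slow or unselective (attack at the quaternary carbon, Lewis-acid isomerisation to a carbonyl compound). In the second stage the alkoxide may trigger E1cB opening of the lactone instead of acyl transfer. Fallback, setting out from 10 and coming back at 15: the same C4–C5 bond is made by radical atom-transfer carbonylation instead of cobaltate chemistry. Epoxide 10 is opened at CH2 with LiI/AcOH in THF to the iodohydrin tert-butyl (3R)-3-hydroxy-4-iodo-3-methylbutanoate F1. Silylation (TESOTf, 2,6-lutidine) gives tert-butyl (3R)-4-iodo-3-methyl-3-(triethylsilyloxy)butanoate F2, which can no longer re-close to the epoxide. Light-accelerated Pd(PPh3)4-catalysed carbonylation of F2 with CO 11 (45 bar), alcohol 4 and K2CO3/DMAP should give the O-triethylsilyl analogue of 13, F3. The step 8 conditions remove the triethylsilyl group together with tert-butyl and TIPS and rejoin the route at 15.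

2. Step 9. Over-reduction to the saturated ester, Z-to-E isomerisation or hydrogenolysis of the newly formed allylic C–O bond may occur on palladium. Fallback, setting out from 15 and coming back at 16: catalytic hydrogenation is replaced by a stoichiometric electron-transfer reduction with activated zinc (Zn(Cu/Ag), MeOH–H2O, rt to 40 °C, Boland reduction). This reduces only conjugated, propargylically oxygenated alkynes, stops at the cis-alkene and involves no metal hydride that could isomerise or cleave the allylic ester. This fallback makes no new compound (F0).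

3. Step 5. Chemoselectivity may be lost, or the basic borohydride medium may drive lactonisation of the 4-hydroxy ester with expulsion of tert-butoxide. Fallback, setting out from 7 and coming back at 8: the dioxolanone is hydrolysed under mild acid (AcOH–H2O 4:1, 40 °C) to (2R)-4-tert-butoxy-2-hydroxy-2-methyl-4-oxobutanoic acid F4. Its free carboxylic acid is then reduced chemoselectively with BH3·SMe2/B(OMe)3 (THF, 0 °C), a non-basic reduction in which acids react far faster than tert-butyl esters, to give diol 8.

**Further compounds**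

F1 | step 7 | tert-butyl (3R)-3-hydroxy-4-iodo-3-methylbutanoate | CC(C)(C)OC(=O)C[C@@](C)(O)CI
F2 | step 7 | tert-butyl (3R)-4-iodo-3-methyl-3-(triethylsilyloxy)butanoate | CC(C)(C)OC(=O)C[C@@](C)(O[Si](CC)(CC)CC)CI
F3 | step 7 | 1-tert-butyl 5-{3-[3,5-dimethoxy-4-(triisopropylsilyloxy)phenyl]prop-2-yn-1-yl} (3S)-3-methyl-3-(triethylsilyloxy)pentanedioate | CC(C)(C)OC(=O)C[C@@](C)(O[Si](CC)(CC)CC)CC(=O)OCC#Cc1cc(OC)c(O[Si](C(C)C)(C(C)C)C(C)C)c(OC)c1
F4 | step 5 | (2R)-4-tert-butoxy-2-hydroxy-2-methyl-4-oxobutanoic acid | CC(C)(C)OC(=O)C[C@@](C)(O)C(=O)O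
F0 | step 9 | none | none
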